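I carry one number through these flasks: the share of isomer of the product A, meaning its amount over the sum of isomer of the product A, target and isomer of the product B (a selectivity).

| flask | starting material | reagent | temperature | remark | time |
|---|---|---|---|---|---|
| elm | 0.10 M | 1 equiv | 20 °C | run made earlier |  |
| oak | 0.10 M | 1.5 equiv | 38 °C | run made earlier |  |
| maple | 0.050 M | 2 equiv | 20 °C | run made earlier |  |
| south-east | 0.10 M | 2.00 equiv | 25 °C |  | 2.0 h |
| north-east | 0.10 M | 2.00 equiv | 50 °C |  | 2.0 h |

| run | time / min | isomer of the product B / % | isomer of the product A / % | target / % | starting material / % |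
|---|---|---|---|---|---|
| elm | 10.0 | 0 | 1.4 | 0.2 | 98.1 |
| elm | 30.0 | 0 | 5.5 | 3.0 | 92.5 |
| elm | 60.0 | 0.9 | 10.1 | 2.2 | 85.7 |
| elm | 80.0 | 1.3 | 13.4 | 3.9 | 81.2 |
| elm | 120 | 1.6 | 18.9 | 4.3 | 74.9 |
| oak | 12.0 | 1.3 | 13.5 | 3.4 | 81.7 |
| oak | 25.0 | 3.0 | 24.2 | 6.4 | 66.4 |
| oak | 40.0 | 4.4 | 33.6 | 7.5 | 53.3 |
| oak | 50.0 | 5.4 | 38.3 | 8.4 | 47.1 |
| oak | 60.0 | 7.5 | 41.8 | 9.6 | 42.1 |
| maple | 25.0 | 0 | 3.7 | 1.4 | 95.0 |
| maple | 50.0 | 0.6 | 9.6 | 2.1 | 88.1 |
| maple | 80.0 | 1.5 | 14.0 | 3.5 | 81.1 |
| maple | 90.0 | 0.9 | 15.0 | 3.7 | 79.1 |
| maple | 120 | 1.6 | 19.3 | 3.1 | 73.3 |

(readings scatter by 0.5 percentage points)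

- the numbers in the tables scatter by 0.5 percentage points (one standard deviation)

- which of these there is most of at the end, counted by the starting material in it, south-east (isomer of the product B / target / starting material / isomer of the product A)
- which of these there is most of at the end, counted by the starting material in it, north-east (isomer of the product B / target / starting material / isomer of the product A)
- the largest of these amounts at the end, in percent of the starting material charged, south-east
- the largest of these amounts at the end, in percent of the starting material charged, north-east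

The last elm reading gives a share of 76.2%. In oak the share reads 74.2% at the first reading and 71.0% at the last, while isomer of the product B over target climbs from 0.382 to 0.781. So I read isomer of the product A as staying put and isomer of the product B as fed by target. Isomer of the product A is then the share times what has reacted, and it passes starting material when starting material falls to share/(1+share), which at the elm share is 43.2%.

The forecast names starting material at 42.5% for south-east and isomer of the product B at 50% for north-east, on the ground that isomer of the product B “forms partly directly and partly from A”. I take its remaining starting material, about 42% in south-east and 1% in north-east, but reckon differently from there. South-east's 42% lies just under my tie line of 43.2%, so my rule leans narrowly to isomer of the product A there, against the forecast. North-east's 1% leaves isomer of the product A just under the oak share of 71.0%, so I name isomer of the product A there.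

South-east gives starting material at 47.2%, and north-east gives isomer of the product A at 68.7%.

    reagent + tight pair → target (k = 14.0 M⁻¹ min⁻¹, Ea = 50.0 kJ mol⁻¹)
    starting material ⇌ tight pair (K = 9.00 × 10⁻⁴, k = 0.0230 min⁻¹, Ea = 97.0 kJ mol⁻¹, ΔH = 18.0 kJ mol⁻¹)
    reagent + loose pair → isomer of the product A (k = 42.0 M⁻¹ min⁻¹, Ea = 49.0 kJ mol⁻¹)
    target ⇌ isomer of the product B (K = 0.890, k = 0.0120 min⁻¹, Ea = 81.0 kJ mol⁻¹, ΔH = 1.00 kJ mol⁻¹)
    tight pair ⇌ loose pair (K = 1.10, k = 91.0 min⁻¹, Ea = 72.0 kJ mol⁻¹, ΔH = −10.0 kJ mol⁻¹)
    (constants at 25 °C)

North-east's isomer of the product A does not drain into isomer of the product B, which stands at 14.4% at the asked time, and after 20.0 h isomer of the product A is still 69.5%. South-east's starting material, 47.2%, stays above the tie line. In the neighbour flask with 0.17 M of starting material, 36.2% is left, below the line. The share then gives 48.6%, and isomer of the product A leads that flask at 47.4%.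

The numbers in the tables are calculated with constants of no real substance; the scatter is artificial.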